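**Plan**
1. Last cut: the O–benzyl bond of the phenol.
2. Main cut: C3a–C4 and C5–C6 of the benzo ring (benzofuran numbering). C4(OMe)–C5(H) is a ketene acetal two-carbon unit. C6 (aryl), C7 (OMe), C7a (O) and C3a are the four diene carbons of the 2-pyrone ring of a 4H-furo[3,2-c]pyran-4-one, whose C4(=O)–O5 bridge can leave as CO2.
3. The furan of that pyranone is cut at C3–C3a and O1–C2 into a 4-hydroxy-2-pyrone and a five-carbon allylic carbonate. The pyrone is cut into an aryl methoxymethyl ketone (as its silyl enol ether) and malonyl dichloride.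
4. Forward order of rings: pyrone (step 3), dihydrofuran (step 6), furan (step 7), benzene (step 8), then debenzylation (step 9).
5. Stereochemistry: the target is achiral; the stereocentres of 9–12 and 15 are racemic and are erased on aromatisation.

Key step: step 8

Remark: racemic intermediates (9–12, 15) are drawn without configuration because every stereocentre is lost before the target; 12 is carried on as its cis/trans mixture.

**Step 1**
Reactants: 1 1-(benzyloxy)-4-bromobenzene; 2 N,2-dimethoxy-N-methylacetamide
Product: 4 1-[4-(benzyloxy)phenyl]-2-methoxyethan-1-one, via arylmagnesium bromide 3 (not isolated)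
Conditions: Mg, I2 (cat.), THF, reflux; then 2, THF, 0 °C to rt; 1 M HCl work-up
Reagents that add atoms: magnesium, [Mg] (present only in intermediate 3)
Why: Grignard formation and Weinreb ketone synthesis: the magnesium-chelated tetrahedral adduct of amide 2 does not collapse until the acidic work-up, so the aryl group is delivered once and the methoxymethyl ketone forms without over-addition; no stereocentre is formed.

**Step 2**
Reactants: 4 1-[4-(benzyloxy)phenyl]-2-methoxyethan-1-one
Product: 5 {(Z)-1-[4-(benzyloxy)phenyl]-2-methoxyethenoxy}trimethylsilane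
Conditions: LiN(SiMe3)2, THF, −78 °C; TMSCl, −78 °C to rt; non-aqueous work-up (pentane, filtration)
Reagents that add atoms: chlorotrimethylsilane, C[Si](C)(C)Cl
Why: Kinetic enolisation and O-silylation (silyl enol ether formation): chelation of lithium by the α-methoxy group should give the Z enol ether, although either geometry serves in step 3; no stereocentre is formed.

**Step 3**
Reactants: 5 {(Z)-1-[4-(benzyloxy)phenyl]-2-methoxyethenoxy}trimethylsilane; 6 malonyl dichloride
Product: 7 6-[4-(benzyloxy)phenyl]-4-hydroxy-5-methoxy-2H-pyran-2-one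
Conditions: Et2O, −78 °C to rt
Reagents that add atoms: none
Why: Pyrone annulation of a silyl enol ether with malonyl dichloride (C-acylation at the methoxy-bearing enol carbon, then lactonisation of the enol oxygen onto the second acyl chloride) is a known route to 5,6-disubstituted 4-hydroxy-2-pyrones, and the substitution pattern of 5 allows only one regiochemistry; no stereocentre is formed.

**Step 4**
Reactants: 8 methyl (E)-4-oxopent-2-enoate
Product: 9 methyl (E)-4-hydroxypent-2-enoate
Conditions: NaBH4, CeCl3·7H2O, MeOH, 0 °C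
Reagents that add atoms: none
Why: Luche reduction: with CeCl3 in methanol the hydride adds 1,2 to the ketone and leaves the conjugated ester and the alkene untouched; the carbinol centre is formed without control (racemic), which does not matter because it is lost by step 7.

**Step 5**
Reactants: 9 methyl (E)-4-hydroxypent-2-enoate
Product: 10 methyl (E)-4-[(methoxycarbonyl)oxy]pent-2-enoate
Conditions: ClCO2Me, pyridine, CH2Cl2, 0 °C
Reagents that add atoms: methyl chloroformate, COC(=O)Cl
Why: Acylation of the secondary allylic alcohol gives the mixed carbonate, which ionises under neutral conditions in step 6 and supplies its own base on decarboxylation; the stereocentre is untouched (racemic).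

**Step 6**
Reactants: 7 6-[4-(benzyloxy)phenyl]-4-hydroxy-5-methoxy-2H-pyran-2-one; 10 methyl (E)-4-[(methoxycarbonyl)oxy]pent-2-enoate
Product: 12 methyl 2-{6-[4-(benzyloxy)phenyl]-7-methoxy-3-methyl-4-oxo-2,3-dihydro-4H-furo[3,2-c]pyran-2-yl}acetate, via C3-allylated pyrone 11 (not isolated)
Conditions: Pd(PPh3)4 (5 mol %), THF, 50 °C; then DBU (0.2 equiv), rt
Reagents that add atoms: none
Why: Tsuji–Trost allylation followed by intramolecular oxa-Michael addition: zerovalent palladium ionises 10 to a π-allyl complex that the soft C3 carbon of the pyronate should attack at the terminus remote from the ester (O-allylated material re-enters the π-allyl manifold), and DBU then closes the C4 oxygen onto the enoate in a 5-exo-trig mode to the angular dihydrofuran that keeps the 2-pyrone; the two new stereocentres are formed without control (racemic cis/trans mixture) and are removed in step 7.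

**Step 7**
Reactants: 12 methyl 2-{6-[4-(benzyloxy)phenyl]-7-methoxy-3-methyl-4-oxo-2,3-dihydro-4H-furo[3,2-c]pyran-2-yl}acetate
Product: 13 methyl 2-{6-[4-(benzyloxy)phenyl]-7-methoxy-3-methyl-4-oxo-4H-furo[3,2-c]pyran-2-yl}acetate
Conditions: DDQ (1.5 equiv), 1,4-dioxane, reflux
Reagents that add atoms: none
Why: DDQ dehydrogenation (hydride abstraction next to the enol-ether π system, then proton loss), a known aromatisation of 2,3-dihydrofuro[3,2-c]coumarins, should convert the dihydrofuran into the furan while the aryl benzyl ether and the ester stay intact; both stereocentres disappear.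

**Step 8**
Reactants: 13 methyl 2-{6-[4-(benzyloxy)phenyl]-7-methoxy-3-methyl-4-oxo-4H-furo[3,2-c]pyran-2-yl}acetate; 14 1,1-dimethoxyethene
Product: 17 methyl 2-{6-[4-(benzyloxy)phenyl]-4,7-dimethoxy-3-methyl-1-benzofuran-2-yl}acetate, via bridged lactone cycloadduct 15 (not isolated), via dihydrobenzofuran ketal 16 (not isolated)
Conditions: 14 (15 equiv), mesitylene, sealed tube, 150 °C
Reagents that add atoms: none
Why: Proposed new method: the nucleophilic CH2 of 14 bonds to C6 of 13, the electrophilic end of the C6=C7–C7a=C3a–C4=O chain, and the developing dimethoxycarbenium carbon bonds to C3a in a polarised, asynchronous inverse-electron-demand [4+2] cycloaddition to 15, which loses the C4(=O)–O5 bridge as CO2 by cycloreversion to 16 and then methanol by 1,2-elimination. The closest known reaction type is the thermal cycloaddition of 2-pyrones bearing an alkoxycarbonyl group (monocyclic or carbocycle-fused) with 1,1-dimethoxyethene, which ends in methoxyarenes after loss of CO2 and methanol; a pyrone whose C3a=C7a diene bond belongs to a furan and that carries oxygen at C7 and C7a has not been used in it, hence the large excess of 14 and the high temperature (12–15 kbar near ambient temperature is the other way to drive it). The benzo ring closes by an intermolecular [4+2] cycloaddition across C3a and C6 (new bonds C3a–C4 and C5–C6) and becomes aromatic through a retro-[4+2] extrusion and an elimination. No stereocentre remains, since the two bridgehead centres of 15 are transient and 17 is achiral. The step needs one regiochemistry, OMe at C4 and H at C5, and the substrate secures it because C6 is the only diene terminus that is an acceptor position of the lactone carbonyl and so pairs with the CH2 of the ketene acetal, while C3a, the α-carbon of that carbonyl, pairs with the acetal carbon. The fully substituted, acyl-deactivated furan should not compete as a diene, the ester and the benzyl ether tolerate the conditions, and the irreversible loss of CO2 together with the benzofuran aromaticity gained pays for the furan sextet interrupted in 15.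

**Step 9**
Reactants: 17 methyl 2-{6-[4-(benzyloxy)phenyl]-4,7-dimethoxy-3-methyl-1-benzofuran-2-yl}acetate
Product: 18 Phenylcandilide B, methyl 2-[6-(4-hydroxyphenyl)-4,7-dimethoxy-3-methyl-1-benzofuran-2-yl]acetate
Conditions: H2 (1 atm), Pd/C (10 wt %), EtOAc–MeOH, rt
Reagents that add atoms: none
Why: Catalytic hydrogenolysis of the aryl benzyl ether frees the phenol, while the tetrasubstituted benzofuran double bond, the aryl methyl ethers and the methyl ester should not be reduced at ambient pressure; no stereocentre is involved.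

**Compound list**
1 | 1-(benzyloxy)-4-bromobenzene | Brc1ccc(OCc2ccccc2)cc1 | starting material
2 | N,2-dimethoxy-N-methylacetamide | COCC(=O)N(C)OC | starting material
3 | [4-(benzyloxy)phenyl]magnesium bromide | Br[Mg]c1ccc(OCc2ccccc2)cc1 | intermediate (not isolated)
4 | 1-[4-(benzyloxy)phenyl]-2-methoxyethan-1-one | COCC(=O)c1ccc(OCc2ccccc2)cc1 | intermediate
5 | {(Z)-1-[4-(benzyloxy)phenyl]-2-methoxyethenoxy}trimethylsilane | CO/C=C(\O[Si](C)(C)C)c1ccc(OCc2ccccc2)cc1 | intermediate
6 | malonyl dichloride (propanedioyl dichloride) | O=C(Cl)CC(=O)Cl | starting material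
7 | 6-[4-(benzyloxy)phenyl]-4-hydroxy-5-methoxy-2H-pyran-2-one | COC1=C(c2ccc(OCc3ccccc3)cc2)OC(=O)C=C1O | intermediate
8 | methyl (E)-4-oxopent-2-enoate | CC(=O)/C=C/C(=O)OC | starting material
9 | methyl (E)-4-hydroxypent-2-enoate (racemic) | COC(=O)/C=C/C(C)O | intermediate
10 | methyl (E)-4-[(methoxycarbonyl)oxy]pent-2-enoate (racemic) | COC(=O)/C=C/C(C)OC(=O)OC | intermediate
11 | methyl (E)-4-{6-[4-(benzyloxy)phenyl]-4-hydroxy-5-methoxy-2-oxo-2H-pyran-3-yl}pent-2-enoate (racemic) | COC(=O)/C=C/C(C)C1=C(O)C(OC)=C(c2ccc(OCc3ccccc3)cc2)OC1=O | intermediate (not isolated)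
12 | methyl 2-{6-[4-(benzyloxy)phenyl]-7-methoxy-3-methyl-4-oxo-2,3-dihydro-4H-furo[3,2-c]pyran-2-yl}acetate (racemic cis/trans mixture) | COC(=O)CC1OC2=C(C1C)C(=O)OC(c1ccc(OCc3ccccc3)cc1)=C2OC | intermediate
13 | methyl 2-{6-[4-(benzyloxy)phenyl]-7-methoxy-3-methyl-4-oxo-4H-furo[3,2-c]pyran-2-yl}acetate | COC(=O)CC1=C(C)C2=C(O1)C(OC)=C(c3ccc(OCc4ccccc4)cc3)OC2=O | intermediate
14 | 1,1-dimethoxyethene | C=C(OC)OC | starting material
15 | [4+2] adduct of 13 and 14: 2-oxabicyclo[2.2.2]oct-5-en-3-one with the lactone bridge C4(=O)–O5 intact, a C(OMe)2–CH2 bridge from C3a to C6, and C2=C3 and C7=C7a double bonds (racemic) | COC(=O)CC1=C(C)C23C(=O)OC(c4ccc(OCc5ccccc5)cc4)(CC2(OC)OC)C(OC)=C3O1 | intermediate (not isolated)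
16 | methyl 2-{6-[4-(benzyloxy)phenyl]-4,4,7-trimethoxy-3-methyl-4,5-dihydro-1-benzofuran-2-yl}acetate | COC(=O)Cc1oc2C(OC)=C(c3ccc(OCc4ccccc4)cc3)CC(OC)(OC)c2c1C | intermediate (not isolated)
17 | methyl 2-{6-[4-(benzyloxy)phenyl]-4,7-dimethoxy-3-methyl-1-benzofuran-2-yl}acetate | COC(=O)Cc1oc2c(OC)c(-c3ccc(OCc4ccccc4)cc3)cc(OC)c2c1C | intermediate
18 | Phenylcandilide B, methyl 2-[6-(4-hydroxyphenyl)-4,7-dimethoxy-3-methyl-1-benzofuran-2-yl]acetate | COC(=O)Cc1oc2c(OC)c(-c3ccc(O)cc3)cc(OC)c2c1C | target

**Step count**
Total: 9 steps. Longest linear sequence: 7 steps (1, 2, 3, 6, 7, 8, 9); steps 4 and 5 form the side branch that joins at step 6.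

**Steps most likely to fail**

Step 8 (the proposed new method). The cycloaddition may not start, because the diene carries two oxygen donors and must give up the furan sextet on the way to the adduct, while the ketene acetal is consumed by oligomerisation at the temperature needed. The fallback abandons the pyrone and builds 17 from the benzene side with known reactions only. It sets out from arylmagnesium bromide 3, which is quenched with trimethyl borate and hydrolysed to [4-(benzyloxy)phenyl]boronic acid F1. Commercial 3-bromo-2-hydroxy-5-methoxybenzaldehyde is O-methylated (MeI, K2CO3, DMF) to 3-bromo-2,5-dimethoxybenzaldehyde F2. Suzuki coupling of F1 and F2 (Pd(PPh3)4, K2CO3, dioxane–water, 90 °C) gives 3-[4-(benzyloxy)phenyl]-2,5-dimethoxybenzaldehyde F3. Baeyer–Villiger oxidation with mCPBA gives 3-[4-(benzyloxy)phenyl]-2,5-dimethoxyphenyl formate F4, and methanolysis (K2CO3, MeOH) gives 3-[4-(benzyloxy)phenyl]-2,5-dimethoxyphenol F5, whose oxygen becomes O1 of the benzofuran. Alkylation with (E)-1-bromobut-2-ene (K2CO3, DMF) gives 1-[4-(benzyloxy)phenyl]-3-[(E)-but-2-en-1-yloxy]-2,5-dimethoxybenzene F6. Aromatic Claisen rearrangement (N,N-diethylaniline, 190 °C) moves the allyl unit to the only free ortho carbon and gives 3-[4-(benzyloxy)phenyl]-6-(but-3-en-2-yl)-2,5-dimethoxyphenol F7. Cross-metathesis with methyl acrylate (second-generation Grubbs catalyst, CH2Cl2, 40 °C) gives methyl (E)-4-{4-[4-(benzyloxy)phenyl]-2-hydroxy-3,6-dimethoxyphenyl}pent-2-enoate F8. DBU closes F8 by oxa-Michael addition to methyl 2-{6-[4-(benzyloxy)phenyl]-4,7-dimethoxy-3-methyl-2,3-dihydro-1-benzofuran-2-yl}acetate F9, and dehydrogenation with DDQ gives 17, where the fallback rejoins the route before step 9.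

Step 6. Allylation may take place at oxygen or at the ester-bearing allyl terminus, and the π-allyl complex may collapse by β-hydride elimination to a dienoate before the pyronate attacks. The fallback forms the C3–C bond by a sigmatropic shift instead of by palladium catalysis. It sets out from 7, which is etherified at the C4 oxygen with (E)-but-2-en-1-ol under Mitsunobu conditions (PPh3, DIAD, THF) to 6-[4-(benzyloxy)phenyl]-4-[(E)-but-2-en-1-yloxy]-5-methoxy-2H-pyran-2-one F10. Claisen rearrangement (toluene, 130 °C, sealed tube) delivers the allyl unit to C3 and gives 6-[4-(benzyloxy)phenyl]-3-(but-3-en-2-yl)-4-hydroxy-5-methoxy-2H-pyran-2-one F11. Cross-metathesis with methyl acrylate (second-generation Grubbs catalyst) gives 11, where the fallback rejoins the route for the DBU-mediated ring closure to 12.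

Step 3. Protodesilylation of the enol ether by the HCl released, acylation at oxygen instead of carbon, and a second acylation of the product by malonyl dichloride may erode the annulation. The fallback assembles the pyrone from a β-keto ester dianion instead. It sets out from arylmagnesium bromide 3, which is added to excess methyl chloroformate at −78 °C to give methyl 4-(benzyloxy)benzoate F12. The dianion of commercial methyl 4-methoxy-3-oxobutanoate (NaH, then n-BuLi, THF, 0 °C) is acylated at its γ-carbon by F12 to give methyl 5-[4-(benzyloxy)phenyl]-4-methoxy-3,5-dioxopentanoate F13. Enol lactonisation (DBU, toluene, reflux) gives 7, where the fallback rejoins the route.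

**Further compounds**
F1 | step 8 | [4-(benzyloxy)phenyl]boronic acid | OB(O)c1ccc(OCc2ccccc2)cc1
F2 | step 8 | 3-bromo-2,5-dimethoxybenzaldehyde | COc1cc(Br)c(OC)c(C=O)c1
F3 | step 8 | 3-[4-(benzyloxy)phenyl]-2,5-dimethoxybenzaldehyde | COc1cc(C=O)c(OC)c(-c2ccc(OCc3ccccc3)cc2)c1
F4 | step 8 | 3-[4-(benzyloxy)phenyl]-2,5-dimethoxyphenyl formate | COc1cc(OC=O)c(OC)c(-c2ccc(OCc3ccccc3)cc2)c1
F5 | step 8 | 3-[4-(benzyloxy)phenyl]-2,5-dimethoxyphenol | COc1cc(O)c(OC)c(-c2ccc(OCc3ccccc3)cc2)c1
F6 | step 8 | 1-[4-(benzyloxy)phenyl]-3-[(E)-but-2-en-1-yloxy]-2,5-dimethoxybenzene | C/C=C/COc1cc(OC)cc(-c2ccc(OCc3ccccc3)cc2)c1OC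
F7 | step 8 | 3-[4-(benzyloxy)phenyl]-6-(but-3-en-2-yl)-2,5-dimethoxyphenol (racemic) | C=CC(C)c1c(OC)cc(-c2ccc(OCc3ccccc3)cc2)c(OC)c1O
F8 | step 8 | methyl (E)-4-{4-[4-(benzyloxy)phenyl]-2-hydroxy-3,6-dimethoxyphenyl}pent-2-enoate (racemic) | COC(=O)/C=C/C(C)c1c(OC)cc(-c2ccc(OCc3ccccc3)cc2)c(OC)c1O
F9 | step 8 | methyl 2-{6-[4-(benzyloxy)phenyl]-4,7-dimethoxy-3-methyl-2,3-dihydro-1-benzofuran-2-yl}acetate (racemic cis/trans mixture) | COC(=O)CC1Oc2c(OC)c(-c3ccc(OCc4ccccc4)cc3)cc(OC)c2C1C
F10 | step 6 | 6-[4-(benzyloxy)phenyl]-4-[(E)-but-2-en-1-yloxy]-5-methoxy-2H-pyran-2-one | C/C=C/COC1=CC(=O)OC(c2ccc(OCc3ccccc3)cc2)=C1OC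
F11 | step 6 | 6-[4-(benzyloxy)phenyl]-3-(but-3-en-2-yl)-4-hydroxy-5-methoxy-2H-pyran-2-one (racemic) | C=CC(C)C1=C(O)C(OC)=C(c2ccc(OCc3ccccc3)cc2)OC1=O
F12 | step 3 | methyl 4-(benzyloxy)benzoate | COC(=O)c1ccc(OCc2ccccc2)cc1
F13 | step 3 | methyl 5-[4-(benzyloxy)phenyl]-4-methoxy-3,5-dioxopentanoate | COC(=O)CC(=O)C(OC)C(=O)c1ccc(OCc2ccccc2)cc1
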